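Time is equal on paper: 80 s of mean residence in the tank gamma, 80 s of run in the flask alpha.

    target ⇌ isomer of the product (K1 = 1.3, k1 = 0.0039 s⁻¹)
    substrate → intermediate A (k2 = 0.0045 s⁻¹)
    intermediate B → intermediate E (k3 = 0.012 s⁻¹)
    intermediate E ⇌ target (K4 = 14, k4 = 0.0024 s⁻¹)
    intermediate C ⇌ intermediate D (K5 = 0.33, k5 = 0.16 s⁻¹)
    intermediate A ⇌ intermediate B (K6 = 0.30, k6 = 0.0051 s⁻¹)
    substrate ⇌ intermediate C (K7 = 0.42, k7 = 0.057 s⁻¹)

- gamma: substrate 2.3 M; one stirred flow tank at steady state, fed with the mixture as stated, mean residence time 80 s
- alpha: substrate 2.3 M; time 80 s; everything together in a closed stirred flask, run for 80 s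

1. the set-up with the highest share of target in all that became target or isomer of the product, at the outlet or at the end ("none" if the first two lie within 2 percentage points) (gamma / alpha / none)
2. share of target in all that became target or isomer of the product, at the outlet or at the end, gamma
3. share of target in all that became target or isomer of the product, at the outlet or at the end, alpha

The isomer of the product is treated here as a correction to target, so the reckoning follows its ratio to target. A bench rule says a slow side step converts, per target, its rate constant times the stay. For the tank gamma that gives

0.0039 s⁻¹ × 80 s = 0.312.

The rule ends where the way back begins to compete with washout, and that ratio is already not negligible: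

0.00300 s⁻¹ / 0.0125 s⁻¹ = 0.240.

The isomer of the product forms from target and leaves by washout and by the back step, so at steady state

0.0039 s⁻¹ / (0.0125 s⁻¹ + 0.00300 s⁻¹) = 0.252.

This number, c(isomer of the product)/c(target), is the isomer ratio, and the share of target is one over one plus it: 79.9% for gamma.

In the flask alpha, target lies 4 steps behind substrate. Early on c(target) therefore grows as time to the power 4, and its mean age is the run divided by 5, 16.0 s. The ratio is then 0.0624, a share of 94.1%. That figure leans high: the forward half-life of substrate towards intermediate C, 12.2 s, is shorter than the run, so the feed sags and target is older than reckoned.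

The forecast names alpha, with 79.9% (79.5% to 80.3%) for gamma and 93.5% (92.5% to 94.5%) for alpha, since "target only appears late, after a lag through the chain of intermediates". Its alpha figure stands lower than the one reckoned here.

The simulation gives 79.9% for gamma and 93.7% for alpha, so alpha leads by 14 percentage points. The flask alpha is not at rest at 80 s: 50.0% of the charge still stands as substrate, and its ratio reads 0.0672. For gamma at ten times the residence time, the tank ratio becomes 0.918, a share of 52.1%, and the run shows 52.1%. Alpha at 800 s shows 60.2%, a ratio of 0.661, which is half of the 1.3 of the pair at equilibrium, thermodynamic control, where the share is 43.5%.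

The numbers are assumed; the rest is arithmetic.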